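**Plan**

1. Retrosynthesis: N1–H is released last from N1–SEM, C4'–H comes from C4'–Cl, and the C2'=C3' double bond from a C3' ketone. The resulting indolin-3-one is cut at N1'–C7a' and C3'–C3a'.
2. Enabling feature: in the N-linked indole, N1' and C3' sit on the adjacent benzenoid carbons C7a' and C3a'. Its five-membered ring B can therefore be formed when an aryne (3-chloro-5-prenylbenzyne) takes up the nitrogen and the ester carbon of an N-(indol-3-yl)glycinate.
3. Further cuts: both aryl–prenyl bonds (Stille), C3–N (Curtius from the indole-3-carboxylic acid) and N–CH2 (alkylation with methyl bromoacetate).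
4. Forward: the benzo ring of the second indole is prepared as a silyl triflate (steps 1–4) and the purchased indole is turned into the glycinate (steps 5–10). Ring B closes in step 11 and is then aromatised, dechlorinated and N-deprotected (steps 12–14).
5. Stereochemistry: the target has no stereocentre and no stereogenic alkene; the racemic carbinol of step 12 disappears on dehydration.

Key step: step 11

Remark: prenyl = 3-methylbut-2-en-1-yl; SEM = 2-(trimethylsilyl)ethoxymethyl; primed locants belong to the N-linked indole, whose five-membered ring is ring B. The palladium-catalysed couplings of the prenylstannane with aryl bromides are assumed to give the linear, unrearranged prenyl arene.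

**Step 1**
Reactants: 1 3-bromo-5-chlorophenol
Product: 2 3-bromo-5-chlorophenyl N-isopropylcarbamate
Conditions: i-PrNCO, Et3N (cat.), CH2Cl2, rt
Reagents that add atoms: isopropyl isocyanate, CC(C)N=C=O
Why: Amine-catalysed carbamoylation of the phenol with the isocyanate installs an O-aryl N–H carbamate that will direct the later ortho-metalation and can be removed by mild E1cB cleavage.

**Step 2**
Reactants: 2 3-bromo-5-chlorophenyl N-isopropylcarbamate; 3 tributyl(3-methylbut-2-en-1-yl)stannane
Product: 4 3-chloro-5-prenylphenyl N-isopropylcarbamate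
Conditions: Pd(PPh3)4 (cat.), DMF, 90 °C
Reagents that add atoms: none
Why: Stille coupling, in which the triphenylphosphine catalyst inserts into C–Br but not C–Cl and the allylpalladium intermediate should couple at its unhindered CH2 terminus to give the linear prenyl arene.

**Step 3**
Reactants: 4 3-chloro-5-prenylphenyl N-isopropylcarbamate
Product: 8 3-chloro-5-prenyl-2-(trimethylsilyl)phenyl N-isopropylcarbamate, via N-silyl carbamate 5 (not isolated), via aryllithium 6 (not isolated), via bis-silyl carbamate 7 (not isolated)
Conditions: TBSOTf, TMEDA, Et2O, 0 °C to rt; n-BuLi (2 equiv), TMEDA, −78 °C; TMSCl, −78 °C to rt; aq. NaHSO4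
Reagents that add atoms: chlorotrimethylsilane, C[Si](C)(C)Cl
Why: Directed ortho metalation, in which in-flask N-silylation masks the N–H, the carbamate oxygen and the chlorine together make C2–H the kinetically most acidic site at −78 °C (where deprotonation of the prenyl CH2, LiCl loss and anionic Fries shift should stay slow), TMSCl traps the aryllithium and the acidic work-up removes the N-silyl group.

**Step 4**
Reactants: 8 3-chloro-5-prenyl-2-(trimethylsilyl)phenyl N-isopropylcarbamate
Product: 10 3-chloro-5-prenyl-2-(trimethylsilyl)phenyl trifluoromethanesulfonate, via silylphenol 9 (not isolated)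
Conditions: DBU, Et2NH, MeCN, 40 °C; then PhNTf2, 40 °C
Reagents that add atoms: N-phenylbis(trifluoromethanesulfonimide), O=S(=O)(N(c1ccccc1)S(=O)(=O)C(F)(F)F)C(F)(F)F
Why: E1cB carbamate cleavage (the expelled isocyanate is scavenged by diethylamine as a urea) frees the phenoxide, which is O-sulfonylated in the same flask, the standard one-pot way to ortho-silylaryl triflates.

**Step 5**
Reactants: 11 methyl 6-bromo-1H-indole-3-carboxylate
Product: 12 methyl 6-bromo-1-SEM-indole-3-carboxylate
Conditions: NaH, DMF, 0 °C; SEMCl, 0 °C to rt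
Reagents that add atoms: 2-(trimethylsilyl)ethoxymethyl chloride, C[Si](C)(C)CCOCCl
Why: N-alkylation of the indolide anion (SN2 at the chloromethyl ether) gives a base-stable N-protecting group that tolerates every later step and is removed with fluoride.

**Step 6**
Reactants: 12 methyl 6-bromo-1-SEM-indole-3-carboxylate; 3 tributyl(3-methylbut-2-en-1-yl)stannane
Product: 13 methyl 6-prenyl-1-SEM-indole-3-carboxylate
Conditions: Pd(PPh3)4 (cat.), DMF, 95 °C
Reagents that add atoms: none
Why: Stille coupling of the aryl bromide with the prenylstannane, a routine way to linear C6-prenyl indoles that leaves the ester and the SEM group untouched.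

**Step 7**
Reactants: 13 methyl 6-prenyl-1-SEM-indole-3-carboxylate
Product: 14 6-prenyl-1-SEM-indole-3-carboxylic acid
Conditions: LiOH·H2O, THF/MeOH/H2O, 60 °C; then 1 M HCl to pH 4, 0 °C
Reagents that add atoms: lithium hydroxide, [Li+].[OH-]
Why: Saponification of the vinylogous carbamate ester needs gentle heating but harms neither the SEM aminal nor the prenyl group, and cold, mild acidification avoids decarboxylation.

**Step 8**
Reactants: 14 6-prenyl-1-SEM-indole-3-carboxylic acid
Product: 17 allyl N-(6-prenyl-1-SEM-indol-3-yl)carbamate, via acyl azide 15 (not isolated), via isocyanate 16 (not isolated)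
Conditions: DPPA, Et3N, toluene, rt then 90 °C; allyl alcohol, 90 °C
Reagents that add atoms: diphenylphosphoryl azide, [N-]=[N+]=NP(=O)(Oc1ccccc1)Oc1ccccc1; allyl alcohol, OCC=C
Why: Curtius rearrangement of the acyl azide formed in the flask places nitrogen on C3, and trapping the isocyanate with allyl alcohol gives a stable Alloc carbamate instead of the oxidation-prone free 3-aminoindole.

**Step 9**
Reactants: 17 allyl N-(6-prenyl-1-SEM-indol-3-yl)carbamate; 18 methyl bromoacetate
Product: 19 methyl N-(allyloxycarbonyl)-N-(6-prenyl-1-SEM-indol-3-yl)glycinate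
Conditions: NaH, DMF, 0 °C; then 18, 0 °C to rt
Reagents that add atoms: none
Why: SN2 N-alkylation of the carbamate anion with the α-bromo ester is clean and stops at mono-alkylation because the nitrogen is carbamate-protected.

**Step 10**
Reactants: 19 methyl N-(allyloxycarbonyl)-N-(6-prenyl-1-SEM-indol-3-yl)glycinate
Product: 21 methyl N-(6-prenyl-1-SEM-indol-3-yl)glycinate, via carbamic acid 20 (not isolated)
Conditions: Pd(PPh3)4 (cat.), morpholine, THF, rt, argon; used at once
Reagents that add atoms: none
Why: Allyl transfer from the carbamate to morpholine through a π-allyl complex of zerovalent palladium (Tsuji–Trost deallylation), followed by loss of CO2, frees the secondary amine under neutral, acid-free conditions that spare the SEM, ester and prenyl groups.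

**Step 11**
Reactants: 21 methyl N-(6-prenyl-1-SEM-indol-3-yl)glycinate; 10 3-chloro-5-prenyl-2-(trimethylsilyl)phenyl trifluoromethanesulfonate
Product: 23 4-chloro-6-prenyl-1-(6-prenyl-1-SEM-indol-3-yl)indolin-3-one, via aryne 22 (not isolated)
Conditions: CsF, MeCN, rt, argon (10 in slight excess)
Reagents that add atoms: none
Why: Fluoride attacks silicon and triflate leaves, so aryne 22 is released slowly; the amine nitrogen of 21 adds to the aryne carbon remote from chlorine (future C7a'), and the aryl anion thus formed next to chlorine (future C3a') attacks the ester carbonyl and expels methoxide, so that N1'–C7a' and C3'–C3a' form in one operation. The closest known reaction type is the aryne insertion of N-aryl α-amino esters with intramolecular acyl capture to give indolin-3-ones, a relative of the acridone synthesis from anthranilates. Ring B closes in a 5-exo-trig mode, the aryl carbanion adding to the ester C=O held by the N–CH2 tether. No stereocentre is formed. The step needs regioselective N-addition, which the C–Cl bond secures by distorting the aryne and stabilising the adjacent carbanion, and this in turn places the prenyl group at C6'. It also needs acyl capture to outrun N–H to carbon proton transfer, which the five-membered transition state and the aprotic medium favour, and attack through nitrogen rather than indole C2, which the more nucleophilic N–H amine should ensure.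

**Step 12**
Reactants: 23 4-chloro-6-prenyl-1-(6-prenyl-1-SEM-indol-3-yl)indolin-3-one
Product: 25 4-chloro-6-prenyl-1-(6-prenyl-1-SEM-indol-3-yl)indole, via indolin-3-ol 24 (not isolated)
Conditions: NaBH4, THF/MeOH, 0 °C; then PPTS (cat.), toluene, 50 °C
Reagents that add atoms: none
Why: Borohydride reduction of the aryl ketone gives a racemic carbinol (hydride adds to either face, which is irrelevant), and mild acid-catalysed dehydration, driven by the nitrogen lone pair and aromatisation, then yields the indole.

**Step 13**
Reactants: 25 4-chloro-6-prenyl-1-(6-prenyl-1-SEM-indol-3-yl)indole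
Product: 26 6-prenyl-1-(6-prenyl-1-SEM-indol-3-yl)indole
Conditions: Pd(OAc)2 (cat.), XPhos (cat.), HCO2Na, DMF, 90 °C
Reagents that add atoms: none
Why: Palladium-catalysed transfer hydrodechlorination, in which the bulky electron-rich biarylphosphine allows insertion into the aryl C–Cl bond, formate replaces chloride and loses CO2, and C–H reductive elimination should be faster than any reaction of the short-lived hydride with the trisubstituted prenyl alkenes.

**Step 14**
Reactants: 26 6-prenyl-1-(6-prenyl-1-SEM-indol-3-yl)indole
Product: 28 6-prenyl-3-(6-prenyl-1H-indol-1-yl)-1H-indole (target), via N-hydroxymethyl indole 27 (not isolated)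
Conditions: TBAF, ethylenediamine, DMF, 80 °C
Reagents that add atoms: none
Why: Fluoride-induced fragmentation of the SEM group (attack at silicon, loss of ethene) gives the N-hydroxymethyl indole, which releases formaldehyde to the diamine scavenger, a standard N-SEM cleavage that leaves the prenyl groups alone.

**Compound list**

1 | 3-bromo-5-chlorophenol | Oc1cc(Cl)cc(Br)c1 | starting material
2 | 3-bromo-5-chlorophenyl N-isopropylcarbamate | CC(C)NC(=O)Oc1cc(Cl)cc(Br)c1 | intermediate
3 | tributyl(3-methylbut-2-en-1-yl)stannane | CCCC[Sn](CCCC)(CCCC)CC=C(C)C | starting material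
4 | 3-chloro-5-prenylphenyl N-isopropylcarbamate | CC(C)NC(=O)Oc1cc(Cl)cc(CC=C(C)C)c1 | intermediate
5 | 3-chloro-5-prenylphenyl N-(tert-butyldimethylsilyl)-N-isopropylcarbamate (formed and consumed in step 3) | CC(C)N(C(=O)Oc1cc(Cl)cc(CC=C(C)C)c1)[Si](C)(C)C(C)(C)C | intermediate
6 | 2-lithio derivative of 5, lithium on the carbon between the carbamate oxygen and chlorine (formed and consumed in step 3) | CC(C)N(C(=O)Oc1cc(CC=C(C)C)cc(Cl)c1[Li])[Si](C)(C)C(C)(C)C | intermediate
7 | 3-chloro-5-prenyl-2-(trimethylsilyl)phenyl N-(tert-butyldimethylsilyl)-N-isopropylcarbamate (formed and consumed in step 3) | CC(C)N(C(=O)Oc1cc(CC=C(C)C)cc(Cl)c1[Si](C)(C)C)[Si](C)(C)C(C)(C)C | intermediate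
8 | 3-chloro-5-prenyl-2-(trimethylsilyl)phenyl N-isopropylcarbamate | CC(C)NC(=O)Oc1cc(CC=C(C)C)cc(Cl)c1[Si](C)(C)C | intermediate
9 | 3-chloro-5-prenyl-2-(trimethylsilyl)phenol (formed and consumed in step 4) | Oc1cc(CC=C(C)C)cc(Cl)c1[Si](C)(C)C | intermediate
10 | 3-chloro-5-prenyl-2-(trimethylsilyl)phenyl trifluoromethanesulfonate | CC(C)=CCc1cc(Cl)c([Si](C)(C)C)c(OS(=O)(=O)C(F)(F)F)c1 | intermediate
11 | methyl 6-bromo-1H-indole-3-carboxylate | COC(=O)c1c[nH]c2cc(Br)ccc12 | starting material
12 | methyl 6-bromo-1-SEM-indole-3-carboxylate | COC(=O)c1cn(COCC[Si](C)(C)C)c2cc(Br)ccc12 | intermediate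
13 | methyl 6-prenyl-1-SEM-indole-3-carboxylate | COC(=O)c1cn(COCC[Si](C)(C)C)c2cc(CC=C(C)C)ccc12 | intermediate
14 | 6-prenyl-1-SEM-indole-3-carboxylic acid | OC(=O)c1cn(COCC[Si](C)(C)C)c2cc(CC=C(C)C)ccc12 | intermediate
15 | 6-prenyl-1-SEM-indole-3-carbonyl azide (formed and consumed in step 8) | [N-]=[N+]=NC(=O)c1cn(COCC[Si](C)(C)C)c2cc(CC=C(C)C)ccc12 | intermediate
16 | 3-isocyanato-6-prenyl-1-SEM-indole (formed and consumed in step 8) | O=C=Nc1cn(COCC[Si](C)(C)C)c2cc(CC=C(C)C)ccc12 | intermediate
17 | allyl N-(6-prenyl-1-SEM-indol-3-yl)carbamate | C=CCOC(=O)Nc1cn(COCC[Si](C)(C)C)c2cc(CC=C(C)C)ccc12 | intermediate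
18 | methyl bromoacetate | COC(=O)CBr | starting material
19 | methyl N-(allyloxycarbonyl)-N-(6-prenyl-1-SEM-indol-3-yl)glycinate | COC(=O)CN(C(=O)OCC=C)c1cn(COCC[Si](C)(C)C)c2cc(CC=C(C)C)ccc12 | intermediate
20 | N-carboxy-N-(6-prenyl-1-SEM-indol-3-yl)glycine methyl ester, the carbamic acid (formed and consumed in step 10) | COC(=O)CN(C(=O)O)c1cn(COCC[Si](C)(C)C)c2cc(CC=C(C)C)ccc12 | intermediate
21 | methyl N-(6-prenyl-1-SEM-indol-3-yl)glycinate | COC(=O)CNc1cn(COCC[Si](C)(C)C)c2cc(CC=C(C)C)ccc12 | intermediate
22 | 3-chloro-5-prenylbenzyne (formed and consumed in step 11) | CC(C)=CCC1=CC#CC(Cl)=C1 | intermediate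
23 | 4-chloro-6-prenyl-1-(6-prenyl-1-SEM-indol-3-yl)indolin-3-one | O=C1CN(c2cn(COCC[Si](C)(C)C)c3cc(CC=C(C)C)ccc23)c2cc(CC=C(C)C)cc(Cl)c21 | intermediate
24 | racemic 4-chloro-6-prenyl-1-(6-prenyl-1-SEM-indol-3-yl)indolin-3-ol (formed and consumed in step 12) | OC1CN(c2cn(COCC[Si](C)(C)C)c3cc(CC=C(C)C)ccc23)c2cc(CC=C(C)C)cc(Cl)c21 | intermediate
25 | 4-chloro-6-prenyl-1-(6-prenyl-1-SEM-indol-3-yl)indole | CC(C)=CCc1cc(Cl)c2ccn(-c3cn(COCC[Si](C)(C)C)c4cc(CC=C(C)C)ccc34)c2c1 | intermediate
26 | 6-prenyl-1-(6-prenyl-1-SEM-indol-3-yl)indole | CC(C)=CCc1ccc2ccn(-c3cn(COCC[Si](C)(C)C)c4cc(CC=C(C)C)ccc34)c2c1 | intermediate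
27 | [6-prenyl-3-(6-prenylindol-1-yl)indol-1-yl]methanol (formed and consumed in step 14) | CC(C)=CCc1ccc2ccn(-c3cn(CO)c4cc(CC=C(C)C)ccc34)c2c1 | intermediate
28 | 6-prenyl-3-(6-prenyl-1H-indol-1-yl)-1H-indole | CC(C)=CCc1ccc2c(-n3ccc4ccc(CC=C(C)C)cc43)c[nH]c2c1 | target

**Step count**

Total: 14 steps. Longest linear sequence: 10 steps (steps 5–14, from 11). The aryne precursor is a four-step side branch (steps 1–4).

**Steps most likely to fail**

Step 11. Three things may go wrong. Proton transfer from N–H to the aryl anion may outrun acyl capture and leave an uncyclised N-aryl glycinate. The regioselectivity of nitrogen addition may erode. The electron-rich amine 21 and the 2-unsubstituted indolinone 23 may oxidise in air during handling.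

The fallback forms the N1'–C3 bond by copper-catalysed Ullmann–Goldberg N-arylation. It sets out from stannane 3 and commercial 6-bromoindole, whose Stille coupling (Pd(PPh3)4, DMF, 95 °C) should give 6-prenyl-1H-indole F1. Part of this is iodinated at C3 (I2, KOH, DMF, rt) to 3-iodo-6-prenyl-1H-indole F2 and then protected (NaH, SEMCl, DMF) as 3-iodo-6-prenyl-1-SEM-indole F3. Coupling of that iodide with a second portion of the 6-prenylindole (copper monoiodide CuI, trans-N,N'-dimethylcyclohexane-1,2-diamine, K3PO4, toluene, 110 °C) should give 26 directly. The route is rejoined at 26, before step 14, and steps 12 and 13 fall away.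

Step 3. The alkyllithium may deprotonate the benzylic-allylic CH2 of the prenyl chain instead of C2–H, and the ortho-lithio chloride may lose LiCl on warming.

The fallback makes the same aryne from the isomeric silyl triflate, with the silyl and triflate positions exchanged, and introduces silicon by halogen–lithium exchange before any prenyl group is present. It sets out from stannane 3 and commercial 4-bromo-2-chlorophenol. Iodination at the only free ortho position (NIS, TsOH cat., MeCN) gives 4-bromo-2-chloro-6-iodophenol F4. O-Silylation with HMDS gives (4-bromo-2-chloro-6-iodophenoxy)trimethylsilane F5. Iodine–lithium exchange (n-BuLi, THF, −100 °C) with retro-Brook O-to-C silyl shift gives the lithium salt of 4-bromo-2-chloro-6-(trimethylsilyl)phenol F6. Quenching with Tf2O in the same flask gives 4-bromo-2-chloro-6-(trimethylsilyl)phenyl triflate F7. Stille coupling with 3 (Pd(PPh3)4, dioxane, 100 °C, no chloride additive) should react only at the bromide, since the triflate is doubly flanked, and give 2-chloro-4-prenyl-6-(trimethylsilyl)phenyl triflate F8. With CsF this releases aryne 22, so the route is rejoined at 22 in step 11 and steps 1–4 are bypassed.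

Step 13. The palladium hydride may shift or saturate the prenyl double bonds, or insertion into the hindered, electron-rich C–Cl bond may be too slow.

The fallback removes chlorine without a hydride source. It sets out from 25, whose Miyaura borylation (Pd2(dba)3, XPhos, B2pin2, KOAc, dioxane, 100 °C) should give 6-prenyl-1-(6-prenyl-1-SEM-indol-3-yl)-4-(4,4,5,5-tetramethyl-1,3,2-dioxaborolan-2-yl)indole F9. Protodeboronation of that boronate (AgNO3 cat., Et3N, EtOH/H2O, 80 °C) returns to the route at 26.

**Further compounds**

F1 | step 11 | 6-prenyl-1H-indole | CC(C)=CCc1ccc2cc[nH]c2c1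
F2 | step 11 | 3-iodo-6-prenyl-1H-indole | CC(C)=CCc1ccc2c(I)c[nH]c2c1
F3 | step 11 | 3-iodo-6-prenyl-1-SEM-indole | CC(C)=CCc1ccc2c(I)cn(COCC[Si](C)(C)C)c2c1
F4 | step 3 | 4-bromo-2-chloro-6-iodophenol | Oc1c(Cl)cc(Br)cc1I
F5 | step 3 | (4-bromo-2-chloro-6-iodophenoxy)trimethylsilane | C[Si](C)(C)Oc1c(Cl)cc(Br)cc1I
F6 | step 3 | 4-bromo-2-chloro-6-(trimethylsilyl)phenol, formed as its lithium salt | Oc1c(Cl)cc(Br)cc1[Si](C)(C)C
F7 | step 3 | 4-bromo-2-chloro-6-(trimethylsilyl)phenyl trifluoromethanesulfonate | O=S(=O)(Oc1c(Cl)cc(Br)cc1[Si](C)(C)C)C(F)(F)F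
F8 | step 3 | 2-chloro-4-prenyl-6-(trimethylsilyl)phenyl trifluoromethanesulfonate | CC(C)=CCc1cc(Cl)c(OS(=O)(=O)C(F)(F)F)c([Si](C)(C)C)c1
F9 | step 13 | 6-prenyl-1-(6-prenyl-1-SEM-indol-3-yl)-4-(4,4,5,5-tetramethyl-1,3,2-dioxaborolan-2-yl)indole | CC(C)=CCc1cc(B2OC(C)(C)C(C)(C)O2)c2ccn(-c3cn(COCC[Si](C)(C)C)c4cc(CC=C(C)C)ccc34)c2c1
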